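**Retrosynthetic overview**
- Feature: in the 1,4-benzodioxane (ring B), O1 and O4 sit on the adjacent ring A carbons C8a and C4a and carry the two-carbon unit C2 (bears ring C)–C3 (bears C9H2OH). Ring B is therefore a ring A o-quinone plus a C2–C3 ketene enolate, and a carboxyl group at C7 (para to O4, meta to O1) makes the two quinone oxygens unequal.
- End game: C7 propenol ⇒ C7 aldehyde (Wittig, then iBu2AlH) ⇒ C7 tert-butyl ester. The cis C3–C9H2OH ⇒ hydroboration of a C3=C9 exocyclic enol ether ⇒ methylenation of a C3 lactone carbonyl.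
- Key disconnection: O1–C2 and O4–C3 of the (2S)-benzodioxin-3-one ⇒ 5-methoxy-7-ester o-quinone + ring C arylacetyl chloride under chiral amine catalysis.
- Rings A and C are bought as arenes, and ring B is the only ring formed (key step). C2 is set by the catalyst and C3 by C2 (substrate control).

Key step: step 8

Assumption: O-benzoylquinine is taken, by analogy, as the pseudoenantiomer that leads to 2S; if the first run shows the opposite sense, O-benzoylquinidine replaces it and nothing else changes.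
Conventions: benzodioxane numbering is O1, C2 (ring C), C3 (C9), O4, C4a, C5 (OMe), C6, C7, C8, C8a. Ar = 3,4-bis(tert-butyldimethylsilyloxy)-5-methoxyphenyl; TBS = tert-butyldimethylsilyl.

**Step 1**
Reactants: 1 3,4-dihydroxy-5-methoxybenzoic acid
Product: 2 tert-butyl 3,4-dihydroxy-5-methoxybenzoate
Conditions: Cl3CC(=NH)OtBu (2 equiv), THF–cyclohexane, rt
Reagents that add atoms: tert-butyl 2,2,2-trichloroacetimidate, CC(C)(C)OC(=N)C(Cl)(Cl)Cl
Why: Imidate esterification, in which only the carboxylic acid is acidic enough to protonate the imidate and take up the tert-butyl group, so the catechol hydroxyls stay free when no Lewis acid is added.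

**Step 2**
Reactants: 2 tert-butyl 3,4-dihydroxy-5-methoxybenzoate
Product: 3 tert-butyl 5-methoxy-3,4-dioxocyclohexa-1,5-diene-1-carboxylate (ring A o-quinone)
Conditions: Ag2O (2.5 equiv), Na2SO4, Et2O–CH2Cl2, 0 °C, dark; filter (Celite), concentrate cold, use at once in step 8
Reagents that add atoms: none
Why: Two-electron catechol-to-o-quinone oxidation under dry, non-nucleophilic conditions, where filtration should leave a solution free of acid and residual oxidant for this dimerisation-prone quinone.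

**Step 3**
Reactants: 4 3,4-dihydroxy-5-methoxybenzaldehyde (5-hydroxyvanillin)
Product: 5 3,4-bis(tert-butyldimethylsilyloxy)-5-methoxybenzaldehyde
Conditions: TBSCl (2.5 equiv), imidazole (5 equiv), DMF, rt
Reagents that add atoms: TBSCl, CC(C)(C)[Si](C)(C)Cl
Why: Imidazole-promoted silylation of both phenols, chosen because aryl silyl ethers tolerate titanium carbene, borane and aluminium hydride reagents and can leave at the end without touching the cinnamyl alcohol.

**Step 4**
Reactants: 5 3,4-bis(tert-butyldimethylsilyloxy)-5-methoxybenzaldehyde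
Product: 6 1,2-bis(tert-butyldimethylsilyloxy)-5-ethenyl-3-methoxybenzene (Ar–CH=CH2)
Conditions: Ph3PCH3Br (1.3 equiv), NaN(SiMe3)2 (1.2 equiv), THF, 0 °C; then 5, −78 °C → rt
Reagents that add atoms: methyltriphenylphosphonium bromide, C[P+](c1ccccc1)(c1ccccc1)c1ccccc1.[Br-]
Why: Wittig methylenation of an aromatic aldehyde with a non-stabilised ylide, made with a slight deficit of base so that no free amide attacks the aryl silyl ethers.

**Step 5**
Reactants: 6 Ar–CH=CH2
Product: 8 2-[3,4-bis(tert-butyldimethylsilyloxy)-5-methoxyphenyl]ethanol, via ring C alkylborane 7 (not isolated)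
Conditions: 9-BBN (1.3 equiv), THF, 0 °C → rt; then 30% H2O2, aq. NaHCO3, 0 °C → rt
Reagents that add atoms: 9-BBN, B1C2CCCC1CCC2 (boron cage held in 7 only); hydrogen peroxide, OO
Why: Anti-Markovnikov hydroboration–oxidation of a styrene, in which bulky 9-BBN places boron on the terminal carbon and the weakly basic peroxide work-up spares the aryl silyl ethers.

**Step 6**
Reactants: 8 2-Ar-ethanol
Product: 10 [3,4-bis(tert-butyldimethylsilyloxy)-5-methoxyphenyl]acetic acid, via arylacetaldehyde 9 (not isolated)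
Conditions: TEMPO (10 mol %), NaClO2 (2 equiv), NaOCl (2 mol %), MeCN–sodium phosphate buffer (pH 6.7), 35 °C
Reagents that add atoms: sodium chlorite, [Na+].[O-]Cl=O
Why: Oxoammonium oxidation of the alcohol to 9 followed by Pinnick-type chlorite oxidation in the same flask at near-neutral pH, a protocol established for electron-rich 2-arylethanols without ring chlorination.

**Step 7**
Reactants: 10 Ar-acetic acid
Product: 11 [3,4-bis(tert-butyldimethylsilyloxy)-5-methoxyphenyl]acetyl chloride
Conditions: (COCl)2 (1.3 equiv), DMF (cat.), CH2Cl2, 0 °C → rt; evaporate, use crude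
Reagents that add atoms: oxalyl chloride, O=C(Cl)C(=O)Cl
Why: Vilsmeier-type acid activation gives the acid chloride with gaseous by-products only, and aryl silyl ethers tolerate the short contact with anhydrous HCl.

**Step 8**
Reactants: 3 ring A o-quinone; 11 Ar-acetyl chloride
Product: 15 tert-butyl (2S)-2-Ar-5-methoxy-3-oxo-2,3-dihydro-1,4-benzodioxine-7-carboxylate, via aryl ketene 12 (not isolated), via ammonium enolate 13 (not isolated), via acylammonium phenoxide 14 (not isolated)
Conditions: 3 (1.0 equiv), O-benzoylquinine (10 mol %), iPr2NEt (1.0 equiv), THF, −78 °C; 11 (1.1 equiv) in THF added slowly; cold dilute-acid quench, quick silica filtration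
Reagents that add atoms: none
Why: Proposed new method: iPr2NEt, with the alkaloid as proton shuttle, dehydrochlorinates 11 to aryl ketene 12, and the quinuclidine nitrogen adds to 12 on the side away from the aryl group to give the (Z)-ammonium enolate 13. The enolate carbon (future C2) bonds to the quinone oxygen on C8a (O1–C2), ring A aromatises to the C4a phenoxide of 14, and this phenoxide attacks the acylammonium carbonyl in a 6-exo-trig acyl substitution (O4–C3) that closes ring B as the lactone and releases the catalyst, so the overall event is a stepwise, asynchronous hetero-[4+2] with O=C8a–C4a=O as the four-atom partner. The closest known reaction type is the cinchona-alkaloid-catalysed [4+2] of acid-chloride-derived ketene enolates with tetrahalo-o-quinones; what is new is an unsymmetrical, halogen-free o-quinone with free C6–H and C8–H positions. C2 is controlled by the catalyst alone: the quinoline and benzoate groups cover one face of the bound enolate so the quinone must approach the other, and the absence of excess base at −78 °C should keep the acidic C2–H of 15 from exchanging. Two selectivities are needed, oxygen over carbon attack and O1 over O4: bonding at the C8a oxygen lets the negative charge build up on the C4a oxygen para to the C7 ester, the better stabilised of the two possible phenoxides, and the C8a oxygen is also the one not flanked by the C5 methoxy group, so electronic and steric bias point the same way. Oxygen attack is favoured because it aromatises ring A in the bond-forming event, and slow addition of 11 keeps 12 dilute, which limits ketene dimerisation and conjugate addition at C8.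

**Step 9**
Reactants: 15 (2S)-lactone
Product: 16 tert-butyl (2S)-2-Ar-5-methoxy-3-methylidene-2,3-dihydro-1,4-benzodioxine-7-carboxylate
Conditions: Cp2TiMe2 (1.5 equiv), toluene, 65 °C, dark, Ar; dilute with hexane, filter through basic alumina
Reagents that add atoms: dimethyltitanocene Cp2TiMe2, [CH3-].[CH3-].[Ti+4].[cH-]1cccc1.[cH-]1cccc1
Why: Petasis methylenation, in which the non-basic Cp2Ti=CH2 leaves the acidic C2–H alone and, with the reagent limited, should prefer the electrophilic, unhindered aryl lactone carbonyl over the conjugated, hindered tert-butyl benzoate.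

**Step 10**
Reactants: 16 exocyclic enol ether
Product: 18 tert-butyl (2S,3R)-2-Ar-3-(hydroxymethyl)-5-methoxy-2,3-dihydro-1,4-benzodioxine-7-carboxylate (cis), via C9 alkylborane 17 (not isolated)
Conditions: 9-BBN (1.5 equiv), THF, 0 °C → rt; then 30% H2O2, aq. NaHCO3, 0 °C
Reagents that add atoms: 9-BBN, B1C2CCCC1CCC2 (boron cage held in 17 only); hydrogen peroxide, OO
Why: Hydroboration–oxidation of an exocyclic enol ether, where the ring oxygen and sterics both send boron to C9, and the C2 aryl group (pseudo-axial to escape allylic strain with the methylidene) blocks one face so that H reaches C3 from the other face and C9 ends up cis to ring C (3R).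

**Step 11**
Reactants: 18 cis alcohol ester
Product: 19 [(2S,3R)-2-Ar-5-methoxy-2,3-dihydro-1,4-benzodioxine-3,7-diyl]dimethanol
Conditions: iBu2AlH (4.5 equiv), CH2Cl2, −78 → 0 °C; aq. potassium sodium tartrate
Reagents that add atoms: none
Why: Ester-to-alcohol reduction with excess aluminium hydride (one equivalent is spent on the free hydroxyl), to which the aryl silyl ethers, the aryl ethers and both stereocentres are inert.

**Step 12**
Reactants: 19 diol
Product: 20 (2S,3R)-2-Ar-3-(hydroxymethyl)-5-methoxy-2,3-dihydro-1,4-benzodioxine-7-carbaldehyde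
Conditions: MnO2 (activated, 15 equiv), CH2Cl2, rt
Reagents that add atoms: none
Why: Chemoselective MnO2 oxidation acts on the benzylic alcohol only and leaves the saturated C9 alcohol, so C9 needs no protecting group.

**Step 13**
Reactants: 20 aldehyde
Product: 21 ethyl (E)-3-[(2S,3R)-2-Ar-3-(hydroxymethyl)-5-methoxy-2,3-dihydro-1,4-benzodioxin-7-yl]prop-2-enoate
Conditions: Ph3P=CHCO2Et (1.5 equiv), toluene, 60 °C
Reagents that add atoms: ethyl (triphenylphosphoranylidene)acetate, CCOC(=O)C=P(c1ccccc1)(c1ccccc1)c1ccccc1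
Why: Wittig olefination with a stabilised ylide under neutral conditions is E-selective with aromatic aldehydes and tolerates the free alcohol and the base-labile aryl silyl ethers.

**Step 14**
Reactants: 21 E-enoate
Product: 22 (E)-3-[(2S,3R)-2-Ar-3-(hydroxymethyl)-5-methoxy-2,3-dihydro-1,4-benzodioxin-7-yl]prop-2-en-1-ol
Conditions: iBu2AlH (4 equiv), CH2Cl2, −78 °C; aq. potassium sodium tartrate
Reagents that add atoms: none
Why: 1,2-Reduction of an α,β-unsaturated ester by iBu2AlH at low temperature gives the E-allylic alcohol without conjugate reduction.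

**Step 15**
Reactants: 22 bis-silyl ether
Product: 23 5-[(2S,3R)-3-(hydroxymethyl)-7-[(E)-3-hydroxyprop-1-enyl]-5-methoxy-2,3-dihydro-1,4-benzodioxin-2-yl]-3-methoxybenzene-1,2-diol (target)
Conditions: Et3N·3HF (5 equiv), degassed THF, 0 °C → rt, Ar
Reagents that add atoms: none
Why: Fluoride-induced cleavage of the two aryl silyl ethers in a slightly acidic, oxygen-free medium avoids the phenoxide conditions under which the free catechol autoxidises and is too mild to ionise the cinnamyl alcohol.

**Compound list**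
1 | 3,4-dihydroxy-5-methoxybenzoic acid | COc1cc(C(=O)O)cc(O)c1O | starting material
2 | tert-butyl 3,4-dihydroxy-5-methoxybenzoate | COc1cc(C(=O)OC(C)(C)C)cc(O)c1O | intermediate
3 | tert-butyl 5-methoxy-3,4-dioxocyclohexa-1,5-diene-1-carboxylate | COC1=CC(C(=O)OC(C)(C)C)=CC(=O)C1=O | intermediate
4 | 3,4-dihydroxy-5-methoxybenzaldehyde | COc1cc(C=O)cc(O)c1O | starting material
5 | 3,4-bis(tert-butyldimethylsilyloxy)-5-methoxybenzaldehyde | COc1cc(C=O)cc(O[Si](C)(C)C(C)(C)C)c1O[Si](C)(C)C(C)(C)C | intermediate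
6 | 1,2-bis(tert-butyldimethylsilyloxy)-5-ethenyl-3-methoxybenzene | C=Cc1cc(OC)c(O[Si](C)(C)C(C)(C)C)c(O[Si](C)(C)C(C)(C)C)c1 | intermediate
7 | 9-(2-Ar-ethyl)-9-borabicyclo[3.3.1]nonane | COc1cc(CCB2C3CCCC2CCC3)cc(O[Si](C)(C)C(C)(C)C)c1O[Si](C)(C)C(C)(C)C | intermediate (not isolated)
8 | 2-[3,4-bis(tert-butyldimethylsilyloxy)-5-methoxyphenyl]ethanol | COc1cc(CCO)cc(O[Si](C)(C)C(C)(C)C)c1O[Si](C)(C)C(C)(C)C | intermediate
9 | [3,4-bis(tert-butyldimethylsilyloxy)-5-methoxyphenyl]acetaldehyde | COc1cc(CC=O)cc(O[Si](C)(C)C(C)(C)C)c1O[Si](C)(C)C(C)(C)C | intermediate (not isolated)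
10 | [3,4-bis(tert-butyldimethylsilyloxy)-5-methoxyphenyl]acetic acid | COc1cc(CC(=O)O)cc(O[Si](C)(C)C(C)(C)C)c1O[Si](C)(C)C(C)(C)C | intermediate
11 | [3,4-bis(tert-butyldimethylsilyloxy)-5-methoxyphenyl]acetyl chloride | COc1cc(CC(=O)Cl)cc(O[Si](C)(C)C(C)(C)C)c1O[Si](C)(C)C(C)(C)C | intermediate
12 | [3,4-bis(tert-butyldimethylsilyloxy)-5-methoxyphenyl]ketene | COc1cc(C=C=O)cc(O[Si](C)(C)C(C)(C)C)c1O[Si](C)(C)C(C)(C)C | intermediate (not isolated)
13 | (Z)-enolate of the N-(Ar-acetyl) O-benzoylquininium ion (zwitterion) | COc1ccc2nccc([C@@H](OC(=O)c3ccccc3)[C@@H]3C[C@@H]4CC[N+]3(C[C@@H]4C=C)/C([O-])=C/c3cc(OC)c(O[Si](C)(C)C(C)(C)C)c(O[Si](C)(C)C(C)(C)C)c3)c2c1 | intermediate (not isolated)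
14 | N-[(2S)-2-Ar-2-(aryloxy)acetyl] O-benzoylquininium C4a phenoxide (zwitterion, O1–C2 formed) | COc1ccc2nccc([C@@H](OC(=O)c3ccccc3)[C@@H]3C[C@@H]4CC[N+]3(C[C@@H]4C=C)C(=O)[C@@H](Oc3cc(C(=O)OC(C)(C)C)cc(OC)c3[O-])c3cc(OC)c(O[Si](C)(C)C(C)(C)C)c(O[Si](C)(C)C(C)(C)C)c3)c2c1 | intermediate (not isolated)
15 | tert-butyl (2S)-2-Ar-5-methoxy-3-oxo-2,3-dihydro-1,4-benzodioxine-7-carboxylate | COc1cc([C@@H]2Oc3cc(C(=O)OC(C)(C)C)cc(OC)c3OC2=O)cc(O[Si](C)(C)C(C)(C)C)c1O[Si](C)(C)C(C)(C)C | intermediate
16 | tert-butyl (2S)-2-Ar-5-methoxy-3-methylidene-2,3-dihydro-1,4-benzodioxine-7-carboxylate | COc1cc([C@@H]2Oc3cc(C(=O)OC(C)(C)C)cc(OC)c3OC2=C)cc(O[Si](C)(C)C(C)(C)C)c1O[Si](C)(C)C(C)(C)C | intermediate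
17 | tert-butyl (2S,3R)-2-Ar-3-[(9-borabicyclo[3.3.1]nonan-9-yl)methyl]-5-methoxy-2,3-dihydro-1,4-benzodioxine-7-carboxylate | COc1cc([C@@H]2Oc3cc(C(=O)OC(C)(C)C)cc(OC)c3O[C@@H]2CB4C5CCCC4CCC5)cc(O[Si](C)(C)C(C)(C)C)c1O[Si](C)(C)C(C)(C)C | intermediate (not isolated)
18 | tert-butyl (2S,3R)-2-Ar-3-(hydroxymethyl)-5-methoxy-2,3-dihydro-1,4-benzodioxine-7-carboxylate | COc1cc([C@@H]2Oc3cc(C(=O)OC(C)(C)C)cc(OC)c3O[C@@H]2CO)cc(O[Si](C)(C)C(C)(C)C)c1O[Si](C)(C)C(C)(C)C | intermediate
19 | [(2S,3R)-2-Ar-5-methoxy-2,3-dihydro-1,4-benzodioxine-3,7-diyl]dimethanol | COc1cc([C@@H]2Oc3cc(CO)cc(OC)c3O[C@@H]2CO)cc(O[Si](C)(C)C(C)(C)C)c1O[Si](C)(C)C(C)(C)C | intermediate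
20 | (2S,3R)-2-Ar-3-(hydroxymethyl)-5-methoxy-2,3-dihydro-1,4-benzodioxine-7-carbaldehyde | COc1cc([C@@H]2Oc3cc(C=O)cc(OC)c3O[C@@H]2CO)cc(O[Si](C)(C)C(C)(C)C)c1O[Si](C)(C)C(C)(C)C | intermediate
21 | ethyl (E)-3-[(2S,3R)-2-Ar-3-(hydroxymethyl)-5-methoxy-2,3-dihydro-1,4-benzodioxin-7-yl]prop-2-enoate | COc1cc([C@@H]2Oc3cc(/C=C/C(=O)OCC)cc(OC)c3O[C@@H]2CO)cc(O[Si](C)(C)C(C)(C)C)c1O[Si](C)(C)C(C)(C)C | intermediate
22 | (E)-3-[(2S,3R)-2-Ar-3-(hydroxymethyl)-5-methoxy-2,3-dihydro-1,4-benzodioxin-7-yl]prop-2-en-1-ol | COc1cc([C@@H]2Oc3cc(/C=C/CO)cc(OC)c3O[C@@H]2CO)cc(O[Si](C)(C)C(C)(C)C)c1O[Si](C)(C)C(C)(C)C | intermediate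
23 | 5-[(2S,3R)-3-(hydroxymethyl)-7-[(E)-3-hydroxyprop-1-enyl]-5-methoxy-2,3-dihydro-1,4-benzodioxin-2-yl]-3-methoxybenzene-1,2-diol | COc1cc([C@@H]2Oc3cc(/C=C/CO)cc(OC)c3O[C@@H]2CO)cc(O)c1O | target

**Step count**
- Total step count: 15.
- Longest linear sequence: 13 (steps 3–15). Steps 1–2 form the two-step ring A branch.

**Steps most likely to fail**

1. **Step 8.**
   - What may go wrong:
     - carbon attack of the enolate at the open ring positions of the quinone (conjugate addition at C8);
     - bonding to the wrong quinone oxygen;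
     - Diels–Alder self-dimerisation or amine-induced redox decay of the quinone;
     - loss of enantiopurity by enolisation at C2.
   - Fallback (known chemistry, sets out from 11 and 2, returns at 15): the two C–O bonds are made one after the other, with the regiochemistry fixed by protection.
     - Acid chloride 11 is esterified with benzyl alcohol and pyridine to benzyl arylacetate F1.
     - Diazo transfer (4-acetamidobenzenesulfonyl azide, DBU, dry MeCN) gives benzyl aryldiazoacetate F2.
     - Catechol 2 is benzylated at its more acidic hydroxyl para to the ester (BnBr 1.0 equiv, KHCO3, DMF) to the mono-benzyl phenol F3, which leaves only the future O1–H free.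
     - Enantioselective carbene O–H insertion of F2 into F3 forms O1–C2 and gives the (S)-aryloxy ester F4. The conditions are PdCl2(PhCN)2, a chiral spiro bis(oxazoline) ligand, NaB[3,5-(CF3)2C6H3]4, CHCl3 and molecular sieves, a known reaction of α-aryl-α-diazoacetates with phenols.
     - Hydrogenolysis (H2, Pd/C, EtOAc) removes both benzyl groups to give the hydroxy acid F5.
     - Carbodiimide lactonisation (EDC·HCl, CH2Cl2, 0 °C) forms O4–C3 and gives 15.

2. **Step 9.**
   - What may go wrong: competing methylenation of the C7 ester, or migration of the exocyclic double bond into ring B with loss of the C2 stereocentre.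
   - Fallback (sets out from 15, returns at 16): C9 is brought in without a titanium carbene, and ring B is opened and closed again.
     - iBu2AlH (1.05 equiv, toluene, −78 °C) reduces only the aryl lactone and gives the lactol F6.
     - Wittig methylenation of its open hydroxy-aldehyde form (Ph3PCH3Br, NaN(SiMe3)2, THF, −78 °C) gives the allyl ether phenol F7.
     - 6-exo iodoetherification (I2, NaHCO3, MeCN, 0 °C) re-forms O4–C3 and gives the iodomethyl benzodioxane F8. Its C3 configuration does not matter.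
     - Dehydroiodination (DBU, dry toluene, 80 °C), for which C3–H is the only β-hydrogen, gives 16.

3. **Step 10.**
   - What may go wrong: poor facial selectivity of the borane, or β-elimination of the aryloxide from the β-aryloxy organoborane with opening of ring B.
   - Fallback (sets out from 16, returns at 19): the net anti-Markovnikov hydration is done through oxygen first and hydride second.
     - Dimethyldioxirane (acetone–CH2Cl2, −78 → 0 °C) epoxidises the enol ether on the face anti to the aryl group and gives the spiro-epoxide F9.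
     - Excess iBu2AlH (CH2Cl2, −78 → 0 °C) opens the acetal C3–O bond and delivers hydride to C3 from the side of the departing oxygen, again anti to the aryl group, so C9 stays cis.
     - The same reagent reduces the tert-butyl ester in that operation, which gives diol 19 directly.

**Further compounds**
F1 | step 8 | benzyl [3,4-bis(tert-butyldimethylsilyloxy)-5-methoxyphenyl]acetate | COc1cc(CC(=O)OCc2ccccc2)cc(O[Si](C)(C)C(C)(C)C)c1O[Si](C)(C)C(C)(C)C
F2 | step 8 | benzyl 2-diazo-2-[3,4-bis(tert-butyldimethylsilyloxy)-5-methoxyphenyl]acetate | COc1cc(C(=[N+]=[N-])C(=O)OCc2ccccc2)cc(O[Si](C)(C)C(C)(C)C)c1O[Si](C)(C)C(C)(C)C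
F3 | step 8 | tert-butyl 4-(benzyloxy)-3-hydroxy-5-methoxybenzoate | COc1cc(C(=O)OC(C)(C)C)cc(O)c1OCc1ccccc1
F4 | step 8 | benzyl (2S)-2-[2-(benzyloxy)-5-(tert-butoxycarbonyl)-3-methoxyphenoxy]-2-[3,4-bis(tert-butyldimethylsilyloxy)-5-methoxyphenyl]acetate | COc1cc([C@H](Oc2cc(C(=O)OC(C)(C)C)cc(OC)c2OCc2ccccc2)C(=O)OCc2ccccc2)cc(O[Si](C)(C)C(C)(C)C)c1O[Si](C)(C)C(C)(C)C
F5 | step 8 | (2S)-2-[5-(tert-butoxycarbonyl)-2-hydroxy-3-methoxyphenoxy]-2-[3,4-bis(tert-butyldimethylsilyloxy)-5-methoxyphenyl]acetic acid | COc1cc([C@H](Oc2cc(C(=O)OC(C)(C)C)cc(OC)c2O)C(=O)O)cc(O[Si](C)(C)C(C)(C)C)c1O[Si](C)(C)C(C)(C)C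
F6 | step 9 | tert-butyl (2S)-2-Ar-3-hydroxy-5-methoxy-2,3-dihydro-1,4-benzodioxine-7-carboxylate (lactol, both C3 epimers) | COc1cc([C@@H]2Oc3cc(C(=O)OC(C)(C)C)cc(OC)c3OC2O)cc(O[Si](C)(C)C(C)(C)C)c1O[Si](C)(C)C(C)(C)C
F7 | step 9 | tert-butyl 3-{[(1R)-1-Ar-prop-2-en-1-yl]oxy}-4-hydroxy-5-methoxybenzoate | COc1cc([C@@H](C=C)Oc2cc(C(=O)OC(C)(C)C)cc(OC)c2O)cc(O[Si](C)(C)C(C)(C)C)c1O[Si](C)(C)C(C)(C)C
F8 | step 9 | tert-butyl (2S)-2-Ar-3-(iodomethyl)-5-methoxy-2,3-dihydro-1,4-benzodioxine-7-carboxylate (both C3 epimers) | COc1cc([C@@H]2Oc3cc(C(=O)OC(C)(C)C)cc(OC)c3OC2CI)cc(O[Si](C)(C)C(C)(C)C)c1O[Si](C)(C)C(C)(C)C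
F9 | step 10 | spiro-epoxide of 16 across C3=C9 (2S,3R; epoxide oxygen anti to Ar) | COc1cc([C@@H]2Oc3cc(C(=O)OC(C)(C)C)cc(OC)c3O[C@]24CO4)cc(O[Si](C)(C)C(C)(C)C)c1O[Si](C)(C)C(C)(C)C
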